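**Retrosynthetic overview**
1. Target ⇒ 3‑methoxy‑1,2‑dioxane + silyl ketene acetal (C2–C3, axial attack on a peroxycarbenium ion, sets C3) ⇒ 3,6‑dimethoxy‑1,2‑dioxane + Et3Al (ethyl onto C6, axial, sets C6).
2. The only ring, the 1,2‑dioxane, is formed once: H2O2 closes a 1,4‑keto aldehyde (C3 aldehyde, C6 ketone) to the cyclic bis‑peroxyketal.
3. Key disconnection C4–C5: the 1,4‑dicarbonyl comes from butanal and a 2‑ethoxy‑1‑alkene by enantioselective oxidative (SOMO) α‑enolation, an enolonium‑type union of two normally nucleophilic α‑carbons; it sets C4.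
4. C6–C7: 1‑ethoxyvinyllithium (acetyl anion equivalent) + the side‑chain allylic bromide.
5. Side chain: (E)‑pent‑2‑enal → (3R)‑allylic alcohol (Et2Zn) → picolinate → anti‑SN2′ with an isobutenyl copper reagent (sets the CH(Et) centre) → allylic oxidation → bromide.

Assumption: every reagent that leaves non‑hydrogen atoms in a product is numbered and listed as a starting material; catalysts, bases and solvents are not numbered.

**Step 1**
Reactants: 1 (E)-pent-2-enal; 2 diethylzinc
Product: 3 (3R,4E)-hept-4-en-3-ol
Conditions: Et2Zn (2 equiv), (2R)-(+)-3-exo-morpholinoisoborneol (4 mol%), hexane/toluene, 0 °C; aq. NH4Cl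
Reagents that add atoms: diethylzinc (2), CC[Zn]CC
Why: Amino‑alcohol‑catalysed enantioselective 1,2‑addition of a dialkylzinc to an aldehyde, in which the (2R)‑ligand zinc alkoxide delivers ethyl to the carbonyl face that gives the 3R carbinol (the antipodal ligand gives 3S) and enals are good substrates.

**Step 2**
Reactants: 3 (3R,4E)-hept-4-en-3-ol; 4 pyridine-2-carboxylic acid
Product: 5 (3R,4E)-hept-4-en-3-yl pyridine-2-carboxylate
Conditions: picolinic acid (1.5 equiv), DCC (1.5 equiv), DMAP (10 mol%), CH2Cl2, 20 °C
Reagents that add atoms: pyridine-2-carboxylic acid (4), OC(=O)c1ccccn1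
Why: Steglich esterification installs the chelating picolinate leaving group at oxygen without touching the stereocentre.

**Step 3**
Reactants: 5 (3R,4E)-hept-4-en-3-yl pyridine-2-carboxylate; 6 (2-methylprop-1-en-1-yl)magnesium bromide
Product: 7 (4R,5E)-4-ethyl-2-methylocta-2,5-diene
Conditions: 6 (2.5 equiv), CuBr·SMe2 (30 mol%), THF/Et2O, −40 to 0 °C; aq. NH4Cl
Reagents that add atoms: (2-methylprop-1-en-1-yl)magnesium bromide (6), CC(C)=C[Mg]Br
Why: Copper‑mediated anti‑SN2′ allylic substitution of a picolinate, in which the alkenylcopper attacks the γ‑carbon anti to the magnesium‑chelated leaving group through the conformer with the carbinol hydrogen eclipsing the alkene, so the 3R centre is relayed to the new 4R centre with an E alkene (the allyl unit is constitutionally symmetric, so γ‑selectivity equals enantiospecificity).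

**Step 4**
Reactants: 7 (4R,5E)-4-ethyl-2-methylocta-2,5-diene; 8 tert-butyl hydroperoxide
Product: 9 (2E,4R,5E)-4-ethyl-2-methylocta-2,5-dien-1-ol
Conditions: SeO2 (0.5 equiv), t-BuOOH (3 equiv), salicylic acid (10 mol%), CH2Cl2, 20 °C
Reagents that add atoms: tert-butyl hydroperoxide (8), CC(C)(C)OO
Why: Riley allylic oxidation (ene reaction then [2,3]‑shift) hydroxylates the E‑methyl group at the more substituted end of the trisubstituted alkene, giving the E allylic alcohol while the slower 1,2‑disubstituted alkene and the stereocentre stay untouched.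

**Step 5**
Reactants: 9 (2E,4R,5E)-4-ethyl-2-methylocta-2,5-dien-1-ol; 10 tetrabromomethane
Product: 11 (2E,4R,5E)-1-bromo-4-ethyl-2-methylocta-2,5-diene
Conditions: CBr4 (1.2 equiv), PPh3 (1.2 equiv), CH2Cl2, 0 °C
Reagents that add atoms: tetrabromomethane (10), BrC(Br)(Br)Br
Why: Appel reaction, an SN2 displacement of the alkoxyphosphonium group by bromide at the primary allylic carbon under neutral conditions without allylic transposition.

**Step 6**
Reactants: 11 (2E,4R,5E)-1-bromo-4-ethyl-2-methylocta-2,5-diene; 12 ethyl vinyl ether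
Product: 14 (4E,6R,7E)-2-ethoxy-6-ethyl-4-methyldeca-1,4,7-triene, via 1-ethoxyvinyllithium 13 (not isolated)
Conditions: ethyl vinyl ether (3 equiv), tert-butyllithium (2 equiv), THF, −78 to 0 °C; then 11, −78 to 20 °C; aq. NaHCO3; filtration through basic alumina
Reagents that add atoms: ethyl vinyl ether (12), C=COCC
Why: SN2 alkylation of a metalated enol ether, a classical acetyl anion equivalent, joins the masked carbonyl carbon C6 to the allylic carbon C7 and leaves the enol ether double bond fixed on the terminal side.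

**Step 7**
Reactants: 14 (4E,6R,7E)-2-ethoxy-6-ethyl-4-methyldeca-1,4,7-triene; 15 butanal; 16 water
Product: 17 (2R,6E,8R,9E)-2,8-diethyl-6-methyl-4-oxododeca-6,9-dienal
Conditions: butanal (3 equiv), (2S,5S)-5-benzyl-2-tert-butyl-3-methylimidazolidin-4-one trifluoroacetate (20 mol%), (NH4)2Ce(NO3)6 (2.2 equiv), NaHCO3 (3 equiv), H2O (2 equiv), DME, −20 °C
Reagents that add atoms: butanal (15), CCCC=O; water (16), O
Why: Proposed new method: organo‑SOMO α‑enolation extended from silyl enol ethers to an alkyl enol ether, in which one‑electron oxidation of the butanal enamine by tetravalent cerium gives a 3π‑electron radical cation (an enolonium equivalent) that is attacked at its α‑carbon by the terminal carbon of the enol ether, the α‑ethoxy radical is oxidised to an oxocarbenium ion and hydrolysed to the ketone, and the benzyl group of the catalyst shields one face of the E radical cation so the bond forms on the open face and sets 2R; the closest known reaction is the enantioselective SOMO α‑enolation of aldehydes with enolsilanes.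

**Step 8**
Reactants: 17 (2R,6E,8R,9E)-2,8-diethyl-6-methyl-4-oxododeca-6,9-dienal; 18 hydrogen peroxide; 19 methanol
Product: 21 (4R)-4-ethyl-6-[(2E,4R,5E)-4-ethyl-2-methylocta-2,5-dien-1-yl]-3,6-dimethoxy-1,2-dioxane, via dioxane-3,6-diol 20 (not isolated)
Conditions: H2O2 (1.5 equiv, dried ethereal solution), TsOH·H2O (5 mol%), Et2O, 0 °C; then MeOH (excess), 4 Å molecular sieves, 0 to 20 °C
Reagents that add atoms: hydrogen peroxide (18), OO; methanol (19), CO
Why: Acid‑catalysed double addition of hydrogen peroxide to a 1,4‑dicarbonyl compound gives the cyclic bis(peroxyhemiketal), as 1,4‑diketones are known to do, and acetal exchange with methanol gives the 3,6‑dimethoxy‑1,2‑dioxane, with C4 not involved and C3 and C6 left as anomeric mixtures that are erased in steps 9 and 10.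

**Step 9**
Reactants: 21 (4R)-4-ethyl-6-[(2E,4R,5E)-4-ethyl-2-methylocta-2,5-dien-1-yl]-3,6-dimethoxy-1,2-dioxane; 22 triethylaluminium
Product: 23 (4R,6R)-4,6-diethyl-6-[(2E,4R,5E)-4-ethyl-2-methylocta-2,5-dien-1-yl]-3-methoxy-1,2-dioxane
Conditions: Et3Al (2.5 equiv), CH2Cl2, −78 to −40 °C; aq. KNaC4H4O6
Reagents that add atoms: triethylaluminium (22), CC[Al](CC)CC
Why: Proposed new method: Et3Al serves as Lewis acid and nucleophile, ionising the more easily ionised tertiary peroxyketal at C6 to a cyclic peroxycarbenium ion and transferring ethyl along the axial trajectory of the half‑chair whose C4 ethyl group is pseudoequatorial, so ethyl enters trans to the C4 ethyl group and the side chain ends equatorial (6R); the closest known reactions are Lewis‑acid‑mediated allylation of cyclic peroxyketals through peroxycarbenium ions and trialkylaluminium alkylation of cyclic ketals and lactol derivatives.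

**Step 10**
Reactants: 23 (4R,6R)-4,6-diethyl-6-[(2E,4R,5E)-4-ethyl-2-methylocta-2,5-dien-1-yl]-3-methoxy-1,2-dioxane; 24 tert-butyl[(1-methoxyethenyl)oxy]dimethylsilane
Product: 25 methyl 2-[(3R,4R,6R)-4,6-diethyl-6-[(2E,4R,5E)-4-ethyl-2-methylocta-2,5-dien-1-yl]-1,2-dioxan-3-yl]acetate
Conditions: 24 (3 equiv), TMSOTf (20 mol%), CH2Cl2, −78 °C; Et3N, then aq. NaHCO3
Reagents that add atoms: tert-butyl[(1-methoxyethenyl)oxy]dimethylsilane (24), C=C(OC)O[Si](C)(C)C(C)(C)C
Why: Mukaiyama‑type substitution of a cyclic peroxyacetal by a silyl ketene acetal through a peroxycarbenium ion, in which the half‑chair that keeps the C4 ethyl group and the C6 side chain equatorial is attacked axially, cis to the C4 ethyl group and trans to the axial C6 ethyl group, giving 3R.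

**Compound list**
1 | (E)-pent-2-enal | CC/C=C/C=O | starting material
2 | diethylzinc | CC[Zn]CC | starting material
3 | (3R,4E)-hept-4-en-3-ol | CC[C@@H](O)/C=C/CC | intermediate
4 | pyridine-2-carboxylic acid (picolinic acid) | OC(=O)c1ccccn1 | starting material
5 | (3R,4E)-hept-4-en-3-yl pyridine-2-carboxylate | CC[C@@H](OC(=O)c1ccccn1)/C=C/CC | intermediate
6 | (2-methylprop-1-en-1-yl)magnesium bromide | CC(C)=C[Mg]Br | starting material
7 | (4R,5E)-4-ethyl-2-methylocta-2,5-diene | CC/C=C/[C@H](C=C(C)C)CC | intermediate
8 | tert-butyl hydroperoxide | CC(C)(C)OO | starting material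
9 | (2E,4R,5E)-4-ethyl-2-methylocta-2,5-dien-1-ol | CC/C=C/[C@H](/C=C(\C)CO)CC | intermediate
10 | tetrabromomethane | BrC(Br)(Br)Br | starting material
11 | (2E,4R,5E)-1-bromo-4-ethyl-2-methylocta-2,5-diene | CC/C=C/[C@H](/C=C(\C)CBr)CC | intermediate
12 | ethyl vinyl ether | C=COCC | starting material
13 | 1-ethoxyvinyllithium | [Li]C(=C)OCC | intermediate (not isolated)
14 | (4E,6R,7E)-2-ethoxy-6-ethyl-4-methyldeca-1,4,7-triene | CC/C=C/[C@H](/C=C(\C)CC(=C)OCC)CC | intermediate
15 | butanal | CCCC=O | starting material
16 | water | O | starting material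
17 | (2R,6E,8R,9E)-2,8-diethyl-6-methyl-4-oxododeca-6,9-dienal | CC/C=C/[C@H](/C=C(\C)CC(=O)C[C@@H](CC)C=O)CC | intermediate
18 | hydrogen peroxide | OO | starting material
19 | methanol | CO | starting material
20 | (4R)-4-ethyl-6-[(2E,4R,5E)-4-ethyl-2-methylocta-2,5-dien-1-yl]-1,2-dioxane-3,6-diol (C3/C6 anomer mixture) | CC/C=C/[C@H](/C=C(\C)CC1(O)C[C@@H](CC)C(O)OO1)CC | intermediate (not isolated)
21 | (4R)-4-ethyl-6-[(2E,4R,5E)-4-ethyl-2-methylocta-2,5-dien-1-yl]-3,6-dimethoxy-1,2-dioxane (C3/C6 anomer mixture) | CC/C=C/[C@H](/C=C(\C)CC1(OC)C[C@@H](CC)C(OC)OO1)CC | intermediate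
22 | triethylaluminium | CC[Al](CC)CC | starting material
23 | (4R,6R)-4,6-diethyl-6-[(2E,4R,5E)-4-ethyl-2-methylocta-2,5-dien-1-yl]-3-methoxy-1,2-dioxane (C3 anomer mixture) | CC/C=C/[C@H](/C=C(\C)C[C@@]1(CC)C[C@@H](CC)C(OC)OO1)CC | intermediate
24 | tert-butyl[(1-methoxyethenyl)oxy]dimethylsilane | C=C(OC)O[Si](C)(C)C(C)(C)C | starting material
25 | methyl 2-[(3R,4R,6R)-4,6-diethyl-6-[(2E,4R,5E)-4-ethyl-2-methylocta-2,5-dien-1-yl]-1,2-dioxan-3-yl]acetate | CC/C=C/[C@H](/C=C(\C)C[C@@]1(CC)C[C@@H](CC)[C@@H](CC(=O)OC)OO1)CC | target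

**Totals**
Total step count: 10. Longest linear sequence: 10 (steps 1 to 10; all other inputs are commercial).

**Three steps most likely to fail**

Step 9 (ethyl transfer to the peroxyketal). There is no precedent for an alkyl nucleophile on a peroxycarbenium ion. Likely failure modes are β‑hydride reduction, loss of the allylic C7 proton to an enol peroxide, attack at the C3 acetal, and O–O cleavage. The fallback sets out from 21 and comes back at 23. A vinyl group is transferred in place of ethyl with K[CH2=CHBF3] and BF3·OEt2 in CH2Cl2/MeCN at −40 °C, with the same axial delivery, to give (4R,6R)-6-ethenyl-4-ethyl-6-[(2E,4R,5E)-4-ethyl-2-methylocta-2,5-dien-1-yl]-3-methoxy-1,2-dioxane F3. Diimide (2‑nitrobenzenesulfonohydrazide, Et3N, CH2Cl2, 20 °C) then reduces only the monosubstituted vinyl group. It spares the 1,2‑disubstituted and trisubstituted alkenes and the O–O bond, and gives 23.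

Step 7 (SOMO coupling with an alkyl enol ether). The enol ether may hydrolyse to the methyl ketone before it is trapped. The oxocarbenium ion may lose the allylic proton and give the conjugated enone. With butanal in excess, aldehyde self‑coupling competes. The fallback sets out from 14 and comes back at 17. N‑Bromosuccinimide in THF/H2O at 0 °C brominates the terminal enol ether carbon and gives the bromomethyl ketone (4E,6R,7E)-1-bromo-6-ethyl-4-methyldeca-4,7-dien-2-one F1. F1 is joined to butanal 15 by photoredox organocatalytic α‑alkylation (Ru(bpy)3Cl2, an imidazolidinone triflate catalyst of the same facial sense, 2,6‑lutidine, DMF, visible light). Here the α‑halo ketone is reduced to an electrophilic α‑keto radical that adds to the chiral enamine, giving 17.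

Step 8 (closure to the 3,6‑dimethoxy‑1,2‑dioxane). The keto aldehyde can instead give 2,5‑dimethoxytetrahydrofurans or a furan, the β,γ‑unsaturated ketone can slip into conjugation, and the product is a four‑component anomer mixture that is hard to purify. The fallback sets out from 17 and comes back at 21. Ethereal H2O2 under dehydrating conditions (P2O5, Et2O/MeCN, 0 °C) closes 17 to the ozonide‑like bicyclic peroxide (5R)-5-ethyl-1-[(2E,4R,5E)-4-ethyl-2-methylocta-2,5-dien-1-yl]-2,3,7-trioxabicyclo[2.2.1]heptane F2, which is constitutionally uniform and can be purified. Methanol with catalytic TsOH then opens the bridging ether oxygen to give 21.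

**Further compounds**
F1 | step 7 | (4E,6R,7E)-1-bromo-6-ethyl-4-methyldeca-4,7-dien-2-one | CC/C=C/[C@H](/C=C(\C)CC(=O)CBr)CC
F2 | step 8 | (5R)-5-ethyl-1-[(2E,4R,5E)-4-ethyl-2-methylocta-2,5-dien-1-yl]-2,3,7-trioxabicyclo[2.2.1]heptane | CC/C=C/[C@H](/C=C(\C)CC12C[C@@H](CC)C(OO1)O2)CC
F3 | step 9 | (4R,6R)-6-ethenyl-4-ethyl-6-[(2E,4R,5E)-4-ethyl-2-methylocta-2,5-dien-1-yl]-3-methoxy-1,2-dioxane | CC/C=C/[C@H](/C=C(\C)C[C@@]1(C=C)C[C@@H](CC)C(OC)OO1)CC
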